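The flavonol is cut through ring C at C4–C4a and O1–C2. This gives an A-ring phenol and a three-carbon β-ketoester that already carries ring B and the C3 oxygen. In the phenol, 5-(benzyloxy)-2,3-dimethoxyphenol, the hydroxyl sits on the future C8a. One neighbour, C8, is blocked by methoxy, so C4a is the only open ortho carbon and the annulation can close in one sense only. Heating it with the α-benzyloxy aroylacetate (Mentzer-type condensation via an acylketene) makes both bonds and the pyranone in one operation. O3, O5 and O2' travel as benzyl ethers and fall together in a final hydrogenolysis. The O5 ether also removes the second hydroxyl that would permit the 5,6,7-isomer.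

Key step: step 7

Remark: the target has no stereocentre and no configurationally stable axis, so it is achiral and there is no enantiomer to select. The one stereocentre of the ketoester and of its open-chain descendants is enolisable, is carried as the racemate and ends as sp2 C3.

Step 1
Reactants: 1 3-hydroxy-4,5-dimethoxybenzaldehyde
Product: 2 3,4-dimethoxy-5-[(triisopropylsilyl)oxy]benzaldehyde
Conditions: TIPSCl, imidazole, DMF, rt
Reagents that add atoms: triisopropylsilyl chloride, CC(C)[Si](Cl)(C(C)C)C(C)C
Why: Imidazole-promoted O-silylation of a phenol; TIPS is chosen because, unlike smaller aryl silyl ethers, it should outlast the basic methanolysis and alkylation of steps 2 and 3, and it is orthogonal to benzyl.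

Step 2
Reactants: 2 3,4-dimethoxy-5-[(triisopropylsilyl)oxy]benzaldehyde
Product: 4 3,4-dimethoxy-5-[(triisopropylsilyl)oxy]phenol, via aryl formate 3 (not isolated)
Conditions: mCPBA, CH2Cl2, 0 °C to rt; aq. NaHCO3 wash; then cat. Et3N, MeOH, rt
Reagents that add atoms: mCPBA, O=C(OO)c1cccc(Cl)c1
Why: Baeyer–Villiger (Dakin-type) oxidation in which the electron-rich aryl group (methoxy para to the formyl carbon) migrates in preference to hydride, after which the very labile formate 3 is transesterified by methanol under amine catalysis that leaves the TIPS ether alone.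

Step 3
Reactants: 4 3,4-dimethoxy-5-[(triisopropylsilyl)oxy]phenol
Product: 5 [5-(benzyloxy)-2,3-dimethoxyphenoxy]triisopropylsilane
Conditions: BnBr, K2CO3, dry DMF, rt
Reagents that add atoms: benzyl bromide, BrCc1ccccc1
Why: Williamson etherification of the only free phenol with a reactive benzylic halide under mild carbonate base, which an aryl TIPS ether tolerates.

Step 4
Reactants: 5 [5-(benzyloxy)-2,3-dimethoxyphenoxy]triisopropylsilane
Product: 6 5-(benzyloxy)-2,3-dimethoxyphenol
Conditions: TBAF, AcOH (1:1), THF, 0 °C
Reagents that add atoms: none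
Why: Fluoride-driven desilylation (Si–F bond strength); acetic acid buffers the phenoxide of this oxidisable ring, and benzyl and methyl ethers are inert.

Step 5
Reactants: 7 2-hydroxy-4-methoxybenzoic acid
Product: 9 2-(benzyloxy)-4-methoxybenzoic acid, via benzyl ester 8 (not isolated)
Conditions: BnBr (2.3 equiv), K2CO3, MeCN, reflux; solvent swap; NaOH, MeOH–H2O, 65 °C; then HCl
Reagents that add atoms: benzyl bromide, BrCc1ccccc1; sodium hydroxide, [Na+].[OH-] (one carboxyl oxygen)
Why: Williamson alkylation of phenol and carboxylate followed by saponification of the benzyl ester, which frees the acid while the aryl benzyl ether is stable to hydroxide.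

Step 6
Reactants: 9 2-(benzyloxy)-4-methoxybenzoic acid; 10 ethyl (benzyloxy)acetate
Product: 12 ethyl 2-(benzyloxy)-3-[2-(benzyloxy)-4-methoxyphenyl]-3-oxopropanoate (racemic), via acid chloride 11 (not isolated)
Conditions: 9, (COCl)2, cat. DMF, CH2Cl2, rt, evaporate; 10 (2.1 equiv), LiHMDS (2.1 equiv), THF, −78 °C, then 11 in THF, −78 °C; AcOH quench
Reagents that add atoms: oxalyl chloride, O=C(Cl)C(=O)Cl (chlorine of 11 only; no reagent atom remains in 12)
Why: Crossed Claisen-type C-acylation of a preformed lithium ester enolate by an aroyl chloride; the second equivalent of enolate takes up the acidic proton of 12, −78 °C keeps the benzyloxy enolate from Wittig rearrangement, and the new stereocentre is enolisable and carried as the racemate.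

Step 7
Reactants: 6 5-(benzyloxy)-2,3-dimethoxyphenol; 12 ethyl 2-(benzyloxy)-3-[2-(benzyloxy)-4-methoxyphenyl]-3-oxopropanoate
Product: 16 3,5-bis(benzyloxy)-2-[2-(benzyloxy)-4-methoxyphenyl]-7,8-dimethoxy-4H-chromen-4-one, via acylketene 13 (not isolated), via aryl ketoester 14 (not isolated), via hydroxyaryl diketone 15 (not isolated)
Conditions: 12 (1.5 equiv, in portions), Ph2O, Ar sweep, short-path head, 160 °C then 240–250 °C (−EtOH, −H2O)
Reagents that add atoms: none
Why: Mentzer thermal pyrone synthesis (the uncatalysed relative of the Simonis reaction): the enol of 12 expels ethanol to give acylketene 13, which phenol 6 traps first at oxygen as ester 14, a capture that is reversible at these temperatures. Irreversible C–C bond formation follows when C4a attacks the ketene carbon while the neighbouring O–H is hydrogen-bonded to the ketene oxygen in a six-membered array (formally a thermal O-to-C acyl shift of 14), and rearomatisation gives the chelated o-hydroxyaryl diketone 15. Ring C then closes by 6-exo-trig addition of the C8a hydroxyl to the B-ring ketone carbon (C2), and the hemiketal loses water; the argon sweep carries off ethanol and water so that neither can cleave 12. The closest known cases are melt or diphenyl ether condensations of resorcinol- and phloroglucinol-type phenols with aroylacetates, α-alkoxy members of which give 3-alkoxyflavones. No stereocentre is created, and the racemic α-carbon of 12, 14 and 15 ends as sp2 C3. The step needs acylation at C4a instead of C6, both being activated by three oxygens, and chromone instead of coumarin formation: delivery from the adjacent hydroxyl, the smaller flank (OH against OMe) and the planar hydrogen-bonded ketone favour C4a, C8 is closed by its methoxy group, O5 is capped so that only one hydroxyl can cyclise, and without acid the crowded α-benzyloxy ketone is not attacked by the ring in the Pechmann sense.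

Step 8
Reactants: 16 3,5-bis(benzyloxy)-2-[2-(benzyloxy)-4-methoxyphenyl]-7,8-dimethoxy-4H-chromen-4-one
Product: 17 3,5-dihydroxy-2-(2-hydroxy-4-methoxyphenyl)-7,8-dimethoxy-4H-chromen-4-one (3,5,2'-trihydroxy-7,8,4'-trimethoxyflavone)
Conditions: H2 (1 atm), 10% Pd/C, EtOAc–MeOH, rt
Reagents that add atoms: none
Why: Catalytic hydrogenolysis cleaves the two aryl benzyl ethers and the C3 enol benzyl ether together under conditions in which methyl ethers and the conjugated chromone C2=C3 bond normally persist.

Compound list
1 | 3-hydroxy-4,5-dimethoxybenzaldehyde | COc1cc(C=O)cc(O)c1OC | starting material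
2 | 3,4-dimethoxy-5-[(triisopropylsilyl)oxy]benzaldehyde | COc1cc(C=O)cc(O[Si](C(C)C)(C(C)C)C(C)C)c1OC | intermediate
3 | 3,4-dimethoxy-5-[(triisopropylsilyl)oxy]phenyl formate | COc1cc(OC=O)cc(O[Si](C(C)C)(C(C)C)C(C)C)c1OC | intermediate
4 | 3,4-dimethoxy-5-[(triisopropylsilyl)oxy]phenol | COc1cc(O)cc(O[Si](C(C)C)(C(C)C)C(C)C)c1OC | intermediate
5 | [5-(benzyloxy)-2,3-dimethoxyphenoxy]triisopropylsilane | COc1cc(OCc2ccccc2)cc(O[Si](C(C)C)(C(C)C)C(C)C)c1OC | intermediate
6 | 5-(benzyloxy)-2,3-dimethoxyphenol | COc1cc(OCc2ccccc2)cc(O)c1OC | intermediate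
7 | 2-hydroxy-4-methoxybenzoic acid | COc1ccc(C(=O)O)c(O)c1 | starting material
8 | benzyl 2-(benzyloxy)-4-methoxybenzoate | COc1ccc(C(=O)OCc2ccccc2)c(OCc2ccccc2)c1 | intermediate
9 | 2-(benzyloxy)-4-methoxybenzoic acid | COc1ccc(C(=O)O)c(OCc2ccccc2)c1 | intermediate
10 | ethyl (benzyloxy)acetate | CCOC(=O)COCc1ccccc1 | starting material
11 | 2-(benzyloxy)-4-methoxybenzoyl chloride | COc1ccc(C(=O)Cl)c(OCc2ccccc2)c1 | intermediate
12 | ethyl 2-(benzyloxy)-3-[2-(benzyloxy)-4-methoxyphenyl]-3-oxopropanoate (racemic, enolisable centre) | CCOC(=O)C(OCc1ccccc1)C(=O)c1ccc(OC)cc1OCc1ccccc1 | intermediate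
13 | 2-(benzyloxy)-3-[2-(benzyloxy)-4-methoxyphenyl]-3-oxoprop-1-en-1-one (acylketene) | COc1ccc(C(=O)C(OCc2ccccc2)=C=O)c(OCc2ccccc2)c1 | intermediate
14 | 5-(benzyloxy)-2,3-dimethoxyphenyl 2-(benzyloxy)-3-[2-(benzyloxy)-4-methoxyphenyl]-3-oxopropanoate (racemic) | COc1cc(OCc2ccccc2)cc(OC(=O)C(OCc2ccccc2)C(=O)c2ccc(OC)cc2OCc2ccccc2)c1OC | intermediate
15 | 2-(benzyloxy)-1-[6-(benzyloxy)-2-hydroxy-3,4-dimethoxyphenyl]-3-[2-(benzyloxy)-4-methoxyphenyl]propane-1,3-dione (racemic, enolisable) | COc1ccc(C(=O)C(OCc2ccccc2)C(=O)c2c(O)c(OC)c(OC)cc2OCc2ccccc2)c(OCc2ccccc2)c1 | intermediate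
16 | 3,5,2'-tris(benzyloxy)-7,8,4'-trimethoxyflavone | COc1ccc(-c2oc3c(OC)c(OC)cc(OCc4ccccc4)c3c(=O)c2OCc2ccccc2)c(OCc2ccccc2)c1 | intermediate
17 | 3,5,2'-trihydroxy-7,8,4'-trimethoxyflavone (achiral) | COc1ccc(-c2oc3c(OC)c(OC)cc(O)c3c(=O)c2O)c(O)c1 | target

Total step count: 8. Longest linear sequence: 6 (steps 1–4, 7, 8).

Steps most likely to fail

Step 7. C-acylation of a mono-phenol may be slow. Thermal decay of the ketoester could then overtake the annulation, through hydrolysis and decarboxylation by released water, ketene self-condensation, or capture of the ketene by the neighbouring 2'-benzyloxy oxygen. Benzyl migration and acylation at the C6 carbon are further competitors. The fallback sets out from 6 and 12 and comes back at 15, and so at 16.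
- Ortho-specific Casnati–Skattebøl formylation of 6 (MgCl2, Et3N, paraformaldehyde, MeCN, reflux) places the C4 carbon on the same single free ortho site and gives 6-(benzyloxy)-2-hydroxy-3,4-dimethoxybenzaldehyde F1.
- MOMCl and iPr2NEt in CH2Cl2 convert F1 into 6-(benzyloxy)-3,4-dimethoxy-2-(methoxymethoxy)benzaldehyde F2.
- Separately, Krapcho de-ethoxycarbonylation of 12 (LiCl, wet DMSO, 140 °C) gives 2-(benzyloxy)-1-[2-(benzyloxy)-4-methoxyphenyl]ethan-1-one F3.
- The lithium enolate of F3 (LiHMDS, THF, −78 °C) adds to F2 to give the aldol 2-(benzyloxy)-3-[6-(benzyloxy)-3,4-dimethoxy-2-(methoxymethoxy)phenyl]-1-[2-(benzyloxy)-4-methoxyphenyl]-3-hydroxypropan-1-one F4.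
- Dess–Martin oxidation of F4 gives 2-(benzyloxy)-1-[6-(benzyloxy)-3,4-dimethoxy-2-(methoxymethoxy)phenyl]-3-[2-(benzyloxy)-4-methoxyphenyl]propane-1,3-dione F5.
- HCl in MeOH–THF at 50 °C removes the MOM group to release 15, which cyclodehydrates under the same acid to 16.

Step 6. Proton transfer from product to enolate, O-acylation or double acylation, and rearrangement of the benzyloxy enolate on warming can all erode the C-acylation. The fallback sets out from 11 and 10 and comes back at 12, forming the C–C bond at the aldehyde oxidation level.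
- Reduction of 11 with LiAlH(OtBu)3 (THF, −78 °C) gives 2-(benzyloxy)-4-methoxybenzaldehyde F6.
- Aldol addition of the lithium enolate of 10 (LiHMDS, THF, −78 °C) to F6 gives ethyl 2-(benzyloxy)-3-[2-(benzyloxy)-4-methoxyphenyl]-3-hydroxypropanoate F7.
- Dess–Martin oxidation of F7 gives 12.

Step 8. Hydrogenolysis may stall at the crowded peri 5-O-benzyl ether, or the C2=C3 bond may be saturated on prolonged exposure. The fallback sets out from 16 and comes back at 17. It is a Lewis-acid ether cleavage with BCl3 and pentamethylbenzene as benzyl cation scavenger (CH2Cl2, −78 °C, MeOH quench). Chelation to the C4 carbonyl speeds cleavage at O3 and O5, and the low temperature spares the methyl ethers. No new compound is made on the way.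

Further compounds
F1 | step 7 | 6-(benzyloxy)-2-hydroxy-3,4-dimethoxybenzaldehyde | COc1cc(OCc2ccccc2)c(C=O)c(O)c1OC
F2 | step 7 | 6-(benzyloxy)-3,4-dimethoxy-2-(methoxymethoxy)benzaldehyde | COCOc1c(OC)c(OC)cc(OCc2ccccc2)c1C=O
F3 | step 7 | 2-(benzyloxy)-1-[2-(benzyloxy)-4-methoxyphenyl]ethan-1-one | COc1ccc(C(=O)COCc2ccccc2)c(OCc2ccccc2)c1
F4 | step 7 | 2-(benzyloxy)-3-[6-(benzyloxy)-3,4-dimethoxy-2-(methoxymethoxy)phenyl]-1-[2-(benzyloxy)-4-methoxyphenyl]-3-hydroxypropan-1-one (racemic mixture of diastereomers) | COCOc1c(OC)c(OC)cc(OCc2ccccc2)c1C(O)C(OCc1ccccc1)C(=O)c1ccc(OC)cc1OCc1ccccc1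
F5 | step 7 | 2-(benzyloxy)-1-[6-(benzyloxy)-3,4-dimethoxy-2-(methoxymethoxy)phenyl]-3-[2-(benzyloxy)-4-methoxyphenyl]propane-1,3-dione (racemic) | COCOc1c(OC)c(OC)cc(OCc2ccccc2)c1C(=O)C(OCc1ccccc1)C(=O)c1ccc(OC)cc1OCc1ccccc1
F6 | step 6 | 2-(benzyloxy)-4-methoxybenzaldehyde | COc1ccc(C=O)c(OCc2ccccc2)c1
F7 | step 6 | ethyl 2-(benzyloxy)-3-[2-(benzyloxy)-4-methoxyphenyl]-3-hydroxypropanoate (racemic mixture of diastereomers) | CCOC(=O)C(OCc1ccccc1)C(O)c1ccc(OC)cc1OCc1ccccc1
F0 | step 8 | none | none
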